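## Retrosynthetic overview

1. Target ⇒ O-silyl γ-lactone ⇒ γ-hydroxy ester (the lactone ring is the last ring closed) ⇒ α-hydroxy aldehyde plus a stabilised ylide that brings the two missing lactone carbons, followed by conjugate reduction.
2. Vicinal C–O stereodiad ⇒ key intermolecular lithium-enolate aldol addition of (2S,5S)-2-tert-butyl-5-methyl-1,3-dioxolan-4-one (from (S)-lactic acid) to (4E,8E)-11-(furan-3-yl)-4,8-dimethylundeca-4,8-dienal. The template sets the quaternary centre; the carbinol centre is then fixed by oxidation and CBS reduction.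
3. Dienal ⇒ two rounds of isopropenyl Grignard addition, Johnson orthoester Claisen rearrangement and ester-to-aldehyde reduction ⇒ 3-(furan-3-yl)propanal ⇒ furan-3-carbaldehyde.
4. Ring order: the furan ring is bought intact; the temporary dioxolanone ring is made before the key step and opened reductively after it; the γ-lactone ring is closed in step 18.

Assumption: iBu2AlH, LiN(iPr)2, isopropenylmagnesium bromide, the stabilised ylide and the oxazaborolidine catalyst are used as bought; C1′ means the carbinol carbon of the side chain.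

## Route

Step 1
Reactants: 1 furan-3-carbaldehyde; 2 methyl (triphenylphosphoranylidene)acetate
Product: 3 methyl (2E)-3-(furan-3-yl)prop-2-enoate
Conditions: CH2Cl2, rt, 12 h
Reagents that add atoms: none
Why: Wittig olefination with a stabilised ylide gives the (E)-acrylate cleanly from a non-enolisable heteroaryl aldehyde, and the alkene geometry is irrelevant because it is saturated next.

Step 2
Reactants: 3 methyl (2E)-3-(furan-3-yl)prop-2-enoate
Product: 4 methyl 3-(furan-3-yl)propanoate
Conditions: NaBH4 (3 equiv), NiCl2·6H2O (0.2 equiv), MeOH, 0 °C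
Reagents that add atoms: none
Why: Nickel boride conjugate reduction saturates only the ester-conjugated alkene and leaves the aromatic furan ring and the ester untouched.

Step 3
Reactants: 4 methyl 3-(furan-3-yl)propanoate
Product: 5 3-(furan-3-yl)propanal
Conditions: iBu2AlH (1.1 equiv), CH2Cl2, −78 °C; MeOH, then aq. Rochelle salt
Reagents that add atoms: none
Why: Partial ester reduction with one equivalent of iBu2AlH at −78 °C stops at the tetrahedral aluminium hemiacetal, which releases the aldehyde only on work-up.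

Step 4
Reactants: 5 3-(furan-3-yl)propanal; 6 isopropenylmagnesium bromide
Product: 7 rac-5-(furan-3-yl)-2-methylpent-1-en-3-ol
Conditions: THF, −78 to 0 °C; aqueous work-up
Reagents that add atoms: none
Why: Grignard 1,2-addition of an alkenyl nucleophile to an unhindered aldehyde is dependable, and the new carbinol centre is left racemic because the next step destroys it.

Step 5
Reactants: 7 rac-5-(furan-3-yl)-2-methylpent-1-en-3-ol; 8 triethyl orthoacetate
Product: 10 ethyl (4E)-7-(furan-3-yl)-4-methylhept-4-enoate, via mixed ketene acetal 9 (not isolated)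
Conditions: MeC(OEt)3 (7 equiv), EtCO2H (0.1 equiv), 140 °C, EtOH distilled off
Reagents that add atoms: none
Why: Johnson orthoester Claisen rearrangement proceeds through a chair transition state with the furylethyl group pseudo-equatorial, which gives the (E)-trisubstituted alkene (typically ≥97:3) while adding the two-carbon ester arm.

Step 6
Reactants: 10 ethyl (4E)-7-(furan-3-yl)-4-methylhept-4-enoate
Product: 11 (4E)-7-(furan-3-yl)-4-methylhept-4-enal
Conditions: iBu2AlH (1.1 equiv), CH2Cl2, −78 °C; MeOH, then aq. Rochelle salt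
Reagents that add atoms: none
Why: Partial ester reduction with iBu2AlH at −78 °C again stops at the aldehyde oxidation level and does not touch the isolated trisubstituted alkene.

Step 7
Reactants: 11 (4E)-7-(furan-3-yl)-4-methylhept-4-enal; 6 isopropenylmagnesium bromide
Product: 12 rac-(6E)-9-(furan-3-yl)-2,6-dimethylnona-1,6-dien-3-ol
Conditions: THF, −78 to 0 °C; aqueous work-up
Reagents that add atoms: none
Why: Grignard 1,2-addition as in step 4 gives the second allylic alcohol, again racemic on purpose because the centre is consumed in the rearrangement.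

Step 8
Reactants: 12 rac-(6E)-9-(furan-3-yl)-2,6-dimethylnona-1,6-dien-3-ol; 8 triethyl orthoacetate
Product: 14 ethyl (4E,8E)-11-(furan-3-yl)-4,8-dimethylundeca-4,8-dienoate, via mixed ketene acetal 13 (not isolated)
Conditions: MeC(OEt)3 (7 equiv), EtCO2H (0.1 equiv), 140 °C, EtOH distilled off
Reagents that add atoms: none
Why: A second Johnson orthoester Claisen rearrangement through the same chair transition state installs the second (E)-trisubstituted alkene without affecting the first.

Step 9
Reactants: 14 ethyl (4E,8E)-11-(furan-3-yl)-4,8-dimethylundeca-4,8-dienoate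
Product: 15 (4E,8E)-11-(furan-3-yl)-4,8-dimethylundeca-4,8-dienal
Conditions: iBu2AlH (1.1 equiv), CH2Cl2, −78 °C; MeOH, then aq. Rochelle salt
Reagents that add atoms: none
Why: Partial ester reduction with iBu2AlH at −78 °C delivers the aldehyde partner for the key step with both alkenes and the furan intact.

Step 10
Reactants: 16 (S)-lactic acid; 17 pivalaldehyde
Product: 18 (2S,5S)-2-tert-butyl-5-methyl-1,3-dioxolan-4-one
Conditions: TsOH·H2O (cat.), H2SO4 (cat.), pentane, reflux, Dean–Stark; recrystallisation from pentane/Et2O at −78 °C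
Reagents that add atoms: none
Why: Acid-catalysed acetalisation with azeotropic water removal gives mainly the cis-dioxolanone, in which the unchanged lactate centre fixes the new acetal centre as S, and low-temperature crystallisation removes the trans isomer (Seebach self-regeneration-of-stereocentres template).

Step 11
Reactants: 18 (2S,5S)-2-tert-butyl-5-methyl-1,3-dioxolan-4-one (1.3 equiv); 15 (4E,8E)-11-(furan-3-yl)-4,8-dimethylundeca-4,8-dienal
Product: 20 (2S,5R)-2-tert-butyl-5-[(4E,8E)-11-(furan-3-yl)-1-hydroxy-4,8-dimethylundeca-4,8-dien-1-yl]-5-methyl-1,3-dioxolan-4-one as a mixture of both C1′ epimers, via lithium enolate 19 (not isolated)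
Conditions: LiN(iPr)2 (1.35 equiv), THF, −78 °C, 30 min; then 15, −78 °C, 1 h; AcOH quench at −78 °C
Reagents that add atoms: none
Why: In this intermolecular lithium-enolate aldol addition the planar enolate keeps only the acetal stereocentre and the aldehyde adds on the face trans to the tert-butyl group (>95:5), which sets the quaternary C–O centre with overall retention of the lactic acid configuration, while the carbinol centre forms as an epimer mixture that steps 12 and 13 converge.

Step 12
Reactants: 20 aldol adduct (both C1′ epimers)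
Product: 21 (2S,5R)-2-tert-butyl-5-[(4E,8E)-11-(furan-3-yl)-4,8-dimethylundeca-4,8-dienoyl]-5-methyl-1,3-dioxolan-4-one
Conditions: Dess–Martin periodinane (1.5 equiv), pyridine (3 equiv), CH2Cl2, 0 °C to rt
Reagents that add atoms: none
Why: Dess–Martin oxidation under buffered conditions converges both carbinol epimers to a single ketone that cannot enolise toward the quaternary centre, without touching the acetal, the alkenes or the furan.

Step 13
Reactants: 21 (2S,5R)-5-acyl dioxolanone
Product: 22 (2S,5R)-2-tert-butyl-5-[(1R,4E,8E)-11-(furan-3-yl)-1-hydroxy-4,8-dimethylundeca-4,8-dien-1-yl]-5-methyl-1,3-dioxolan-4-one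
Conditions: (S)-2-methyl-CBS-oxazaborolidine [(3aS)-1-methyl-3,3-diphenyltetrahydro-1H,3H-pyrrolo[1,2-c][1,3,2]oxazaborole, C18H20BNO] (0.2 equiv), catecholborane (1.8 equiv), toluene, −78 to −20 °C
Reagents that add atoms: none
Why: In this Corey–Bakshi–Shibata reduction the ketone binds with the quaternary dioxolanone carbon as the large group and the CH2 chain as the small group, so the (S)-catalyst delivers hydride to give the (R)-carbinol by reagent control, and catecholborane does not hydroborate the trisubstituted alkenes at this temperature.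

Step 14
Reactants: 22 (1′R)-hydroxy dioxolanone
Product: 23 (2S,5R)-2-tert-butyl-5-[(1R,4E,8E)-1-{[tert-butyl(dimethyl)silyl]oxy}-11-(furan-3-yl)-4,8-dimethylundeca-4,8-dien-1-yl]-5-methyl-1,3-dioxolan-4-one
Conditions: TBSOTf (1.5 equiv), 2,6-lutidine (3 equiv), CH2Cl2, −78 to 0 °C
Reagents that add atoms: tert-butyldimethylsilyl trifluoromethanesulfonate, CC(C)(C)[Si](C)(C)OS(=O)(=O)C(F)(F)F
Why: Silyl ether formation with the reactive silyl triflate and a hindered base protects the hindered secondary alcohol, so that later only the primary alcohol is oxidised and only the tertiary hydroxyl can close the lactone.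

Step 15
Reactants: 23 silyl-protected dioxolanone
Product: 24 (2S,3R,6E,10E)-3-{[tert-butyl(dimethyl)silyl]oxy}-13-(furan-3-yl)-2,6,10-trimethyltrideca-6,10-diene-1,2-diol
Conditions: LiAlH4 (2 equiv), Et2O, 0 °C; Fieser work-up
Reagents that add atoms: none
Why: Hydride reduction of the acylal ester gives the primary alcohol and expels the pivalaldehyde unit (reduced to neopentyl alcohol), which unmasks the tertiary alcohol with both stereocentres untouched.

Step 16
Reactants: 24 silyl-protected 1,2-diol
Product: 25 (2R,3R,6E,10E)-3-{[tert-butyl(dimethyl)silyl]oxy}-13-(furan-3-yl)-2-hydroxy-2,6,10-trimethyltrideca-6,10-dienal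
Conditions: SO3·pyridine (3 equiv), DMSO, Et3N (5 equiv), CH2Cl2, 0 °C; used crude
Reagents that add atoms: none
Why: Parikh–Doering oxidation converts only the primary alcohol because the tertiary one cannot be oxidised and activated DMSO does not cleave the 1,2-diol, and the quaternary α-carbon cannot epimerise (the descriptor changes from 2S to 2R only through CIP priorities).

Step 17
Reactants: 25 α-hydroxy aldehyde; 2 methyl (triphenylphosphoranylidene)acetate
Product: 26 methyl (2E,4S,5R,8E,12E)-5-{[tert-butyl(dimethyl)silyl]oxy}-15-(furan-3-yl)-4-hydroxy-4,8,12-trimethylpentadeca-2,8,12-trienoate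
Conditions: 2 (1.5 equiv), toluene, 60 °C
Reagents that add atoms: none
Why: Wittig olefination with the stabilised ylide adds the two remaining lactone carbons as an (E)-enoate and tolerates the free tertiary alcohol, and any (Z)-isomer merely closes to the butenolide, which converges in step 18.

Step 18
Reactants: 26 γ-hydroxy enoate
Product: 28 (5S)-5-[(1R,4E,8E)-1-{[tert-butyl(dimethyl)silyl]oxy}-11-(furan-3-yl)-4,8-dimethylundeca-4,8-dien-1-yl]-5-methyloxolan-2-one, via hydroxy ester 27 (not isolated)
Conditions: NaBH4 (4 equiv), NiCl2·6H2O (0.3 equiv), MeOH/THF, 0 °C; then pyridinium p-toluenesulfonate (0.1 equiv), toluene, 60 °C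
Reagents that add atoms: none
Why: Nickel boride conjugate reduction saturates only the ester-conjugated alkene (the trisubstituted alkenes and the furan are inert), and the resulting γ-hydroxy ester lactonises under mild acid through the tertiary hydroxyl with retention at the quaternary centre.

Step 19
Reactants: 28 silyl-protected lactone
Product: 29 (5S)-5-[(1R,4E,8E)-11-(furan-3-yl)-1-hydroxy-4,8-dimethylundeca-4,8-dien-1-yl]-5-methyloxolan-2-one (CNP0359258.1)
Conditions: HF·pyridine, pyridine, THF, 0 °C to rt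
Reagents that add atoms: none
Why: Fluoride-mediated silyl ether cleavage under buffered, non-equilibrating conditions frees the secondary alcohol without translactonisation and without harming the furan or the alkenes.

## Compound list

1 | furan-3-carbaldehyde | O=Cc1ccoc1 | starting material
2 | methyl (triphenylphosphoranylidene)acetate | COC(=O)C=P(c1ccccc1)(c1ccccc1)c1ccccc1 | starting material
3 | methyl (2E)-3-(furan-3-yl)prop-2-enoate | COC(=O)/C=C/c1ccoc1 | intermediate
4 | methyl 3-(furan-3-yl)propanoate | COC(=O)CCc1ccoc1 | intermediate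
5 | 3-(furan-3-yl)propanal | O=CCCc1ccoc1 | intermediate
6 | isopropenylmagnesium bromide (prop-1-en-2-ylmagnesium bromide) | C=C(C)[Mg]Br | starting material
7 | rac-5-(furan-3-yl)-2-methylpent-1-en-3-ol | C=C(C)C(O)CCc1ccoc1 | intermediate
8 | triethyl orthoacetate (1,1,1-triethoxyethane) | CCOC(C)(OCC)OCC | starting material
9 | 3-{3-[(1-ethoxyethenyl)oxy]-4-methylpent-4-en-1-yl}furan (mixed ketene acetal) | C=C(OCC)OC(CCc1ccoc1)C(C)=C | intermediate
10 | ethyl (4E)-7-(furan-3-yl)-4-methylhept-4-enoate | CCOC(=O)CC/C(C)=C/CCc1ccoc1 | intermediate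
11 | (4E)-7-(furan-3-yl)-4-methylhept-4-enal | O=CCC/C(C)=C/CCc1ccoc1 | intermediate
12 | rac-(6E)-9-(furan-3-yl)-2,6-dimethylnona-1,6-dien-3-ol | C=C(C)C(O)CC/C(C)=C/CCc1ccoc1 | intermediate
13 | 3-[(3E)-7-[(1-ethoxyethenyl)oxy]-4,8-dimethylnona-3,8-dien-1-yl]furan (mixed ketene acetal) | C=C(OCC)OC(CC/C(C)=C/CCc1ccoc1)C(C)=C | intermediate
14 | ethyl (4E,8E)-11-(furan-3-yl)-4,8-dimethylundeca-4,8-dienoate | CCOC(=O)CC/C(C)=C/CC/C(C)=C/CCc1ccoc1 | intermediate
15 | (4E,8E)-11-(furan-3-yl)-4,8-dimethylundeca-4,8-dienal | O=CCC/C(C)=C/CC/C(C)=C/CCc1ccoc1 | intermediate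
16 | (S)-lactic acid | C[C@H](O)C(=O)O | starting material
17 | pivalaldehyde (2,2-dimethylpropanal) | CC(C)(C)C=O | starting material
18 | (2S,5S)-2-tert-butyl-5-methyl-1,3-dioxolan-4-one | C[C@H]1C(=O)O[C@H](O1)C(C)(C)C | intermediate
19 | lithium (2S)-2-tert-butyl-5-methyl-1,3-dioxol-4-olate (lithium enolate) | CC1=C([O-])O[C@H](O1)C(C)(C)C.[Li+] | intermediate
20 | (2S,5R)-2-tert-butyl-5-[(4E,8E)-11-(furan-3-yl)-1-hydroxy-4,8-dimethylundeca-4,8-dien-1-yl]-5-methyl-1,3-dioxolan-4-one, both C1′ epimers | C[C@@]1(C(O)CC/C(C)=C/CC/C(C)=C/CCc2ccoc2)C(=O)O[C@H](O1)C(C)(C)C | intermediate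
21 | (2S,5R)-2-tert-butyl-5-[(4E,8E)-11-(furan-3-yl)-4,8-dimethylundeca-4,8-dienoyl]-5-methyl-1,3-dioxolan-4-one | C[C@@]1(C(=O)CC/C(C)=C/CC/C(C)=C/CCc2ccoc2)C(=O)O[C@H](O1)C(C)(C)C | intermediate
22 | (2S,5R)-2-tert-butyl-5-[(1R,4E,8E)-11-(furan-3-yl)-1-hydroxy-4,8-dimethylundeca-4,8-dien-1-yl]-5-methyl-1,3-dioxolan-4-one | C[C@@]1([C@H](O)CC/C(C)=C/CC/C(C)=C/CCc2ccoc2)C(=O)O[C@H](O1)C(C)(C)C | intermediate
23 | (2S,5R)-2-tert-butyl-5-[(1R,4E,8E)-1-{[tert-butyl(dimethyl)silyl]oxy}-11-(furan-3-yl)-4,8-dimethylundeca-4,8-dien-1-yl]-5-methyl-1,3-dioxolan-4-one | C[C@@]1([C@H](O[Si](C)(C)C(C)(C)C)CC/C(C)=C/CC/C(C)=C/CCc2ccoc2)C(=O)O[C@H](O1)C(C)(C)C | intermediate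
24 | (2S,3R,6E,10E)-3-{[tert-butyl(dimethyl)silyl]oxy}-13-(furan-3-yl)-2,6,10-trimethyltrideca-6,10-diene-1,2-diol | OC[C@](C)(O)[C@H](O[Si](C)(C)C(C)(C)C)CC/C(C)=C/CC/C(C)=C/CCc1ccoc1 | intermediate
25 | (2R,3R,6E,10E)-3-{[tert-butyl(dimethyl)silyl]oxy}-13-(furan-3-yl)-2-hydroxy-2,6,10-trimethyltrideca-6,10-dienal | O=C[C@](C)(O)[C@H](O[Si](C)(C)C(C)(C)C)CC/C(C)=C/CC/C(C)=C/CCc1ccoc1 | intermediate
26 | methyl (2E,4S,5R,8E,12E)-5-{[tert-butyl(dimethyl)silyl]oxy}-15-(furan-3-yl)-4-hydroxy-4,8,12-trimethylpentadeca-2,8,12-trienoate | COC(=O)/C=C/[C@](C)(O)[C@H](O[Si](C)(C)C(C)(C)C)CC/C(C)=C/CC/C(C)=C/CCc1ccoc1 | intermediate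
27 | methyl (4S,5R,8E,12E)-5-{[tert-butyl(dimethyl)silyl]oxy}-15-(furan-3-yl)-4-hydroxy-4,8,12-trimethylpentadeca-8,12-dienoate | COC(=O)CC[C@](C)(O)[C@H](O[Si](C)(C)C(C)(C)C)CC/C(C)=C/CC/C(C)=C/CCc1ccoc1 | intermediate
28 | (5S)-5-[(1R,4E,8E)-1-{[tert-butyl(dimethyl)silyl]oxy}-11-(furan-3-yl)-4,8-dimethylundeca-4,8-dien-1-yl]-5-methyloxolan-2-one | C/C(=C\CCc1ccoc1)CC/C=C(\C)CC[C@@H](O[Si](C)(C)C(C)(C)C)[C@]1(C)CCC(=O)O1 | intermediate
29 | (5S)-5-[(1R,4E,8E)-11-(furan-3-yl)-1-hydroxy-4,8-dimethylundeca-4,8-dien-1-yl]-5-methyloxolan-2-one | C/C(=C\CCc1ccoc1)CC/C=C(\C)CC[C@@H](O)[C@]1(C)CCC(=O)O1 | target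

## Step count and risk

Total steps: 19. Longest linear sequence: 18 steps (steps 1–9, then 11–19); step 10 is a one-step side branch.

Three steps most likely to fail:

**Step 11 (aldol).** The enolate is thermally labile and the aldehyde is enolisable, so proton transfer or enolate decomposition can erode the yield. The fallback sets out from ester 14 and comes back at ketone 21. The ester is treated with MeNH(OMe)·HCl and iPrMgCl (THF, −20 °C) to give the Weinreb amide (4E,8E)-11-(furan-3-yl)-N-methoxy-N,4,8-trimethylundeca-4,8-dienamide F1. This amide acylates lithium enolate 19 (THF, −78 to −40 °C) in a Claisen-type condensation on the same face trans to the tert-butyl group; the chelated tetrahedral intermediate prevents over-addition and collapses to 21 on work-up. Steps 9, 11 and 12 are bypassed.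

**Step 13 (CBS reduction).** The ketone is hindered, carries coordinating oxygens and may be mismatched with the catalyst, so the diastereomer ratio could be low. The fallback sets out from aldehyde 15 and comes back at target 29, setting both centres with a titanium tartrate epoxidation instead.
- Addition of isopropenylmagnesium bromide 6 (THF, −78 °C) gives rac-(6E,10E)-13-(furan-3-yl)-2,6,10-trimethyltrideca-1,6,10-trien-3-ol F2.
- Sharpless kinetic resolution (Ti(OiPr)4, D-(−)-diisopropyl tartrate, t-BuOOH 0.45 equiv, 4 Å sieves, CH2Cl2, −20 °C) epoxidises only the hydroxyl-directed allylic alkene of the fast-reacting (R)-enantiomer, erythro-selectively, to give (1R,4E,8E)-11-(furan-3-yl)-4,8-dimethyl-1-[(2S)-2-methyloxiran-2-yl]undeca-4,8-dien-1-ol F3.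
- Sodium dimethyl malonate (dimethyl malonate, NaOMe, MeOH, reflux) opens the epoxide at its CH2 terminus, and the tertiary alkoxide closes to methyl (5S)-5-[(1R,4E,8E)-11-(furan-3-yl)-1-hydroxy-4,8-dimethylundeca-4,8-dien-1-yl]-5-methyl-2-oxooxolane-3-carboxylate F4 (C3 epimers).
- Krapcho dealkoxycarbonylation (LiCl, wet DMSO, 140 °C) then gives 29.

**Step 18 (conjugate reduction and lactonisation).** Over-reduction of an isolated alkene, loss of the γ-oxygen or incomplete ring closure are possible. The fallback sets out from diol 24 and comes back at silyl lactone 28 without ever forming the enoate.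
- Selective tosylation of the primary alcohol (TsCl, pyridine, 0 °C) gives (2S,3R,6E,10E)-3-{[tert-butyl(dimethyl)silyl]oxy}-13-(furan-3-yl)-2-hydroxy-2,6,10-trimethyltrideca-6,10-dien-1-yl 4-methylbenzenesulfonate F5.
- K2CO3 in MeOH closes it to tert-butyl({(1R,4E,8E)-11-(furan-3-yl)-4,8-dimethyl-1-[(2S)-2-methyloxiran-2-yl]undeca-4,8-dien-1-yl}oxy)dimethylsilane F6.
- Sodium dimethyl malonate (dimethyl malonate, NaOMe, MeOH, reflux) gives methyl (5S)-5-[(1R,4E,8E)-1-{[tert-butyl(dimethyl)silyl]oxy}-11-(furan-3-yl)-4,8-dimethylundeca-4,8-dien-1-yl]-5-methyl-2-oxooxolane-3-carboxylate F7 (C3 epimers).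
- Krapcho dealkoxycarbonylation (LiCl, wet DMSO, 140 °C) gives 28.

## Further compounds

F1 | step 11 | (4E,8E)-11-(furan-3-yl)-N-methoxy-N,4,8-trimethylundeca-4,8-dienamide | CON(C)C(=O)CC/C(C)=C/CC/C(C)=C/CCc1ccoc1
F2 | step 13 | rac-(6E,10E)-13-(furan-3-yl)-2,6,10-trimethyltrideca-1,6,10-trien-3-ol | C=C(C)C(O)CC/C(C)=C/CC/C(C)=C/CCc1ccoc1
F3 | step 13 | (1R,4E,8E)-11-(furan-3-yl)-4,8-dimethyl-1-[(2S)-2-methyloxiran-2-yl]undeca-4,8-dien-1-ol | C[C@]1(CO1)[C@H](O)CC/C(C)=C/CC/C(C)=C/CCc2ccoc2
F4 | step 13 | methyl (5S)-5-[(1R,4E,8E)-11-(furan-3-yl)-1-hydroxy-4,8-dimethylundeca-4,8-dien-1-yl]-5-methyl-2-oxooxolane-3-carboxylate (C3 epimers) | COC(=O)C1C[C@](C)(OC1=O)[C@H](O)CC/C(C)=C/CC/C(C)=C/CCc2ccoc2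
F5 | step 18 | (2S,3R,6E,10E)-3-{[tert-butyl(dimethyl)silyl]oxy}-13-(furan-3-yl)-2-hydroxy-2,6,10-trimethyltrideca-6,10-dien-1-yl 4-methylbenzenesulfonate | Cc1ccc(cc1)S(=O)(=O)OC[C@](C)(O)[C@H](O[Si](C)(C)C(C)(C)C)CC/C(C)=C/CC/C(C)=C/CCc2ccoc2
F6 | step 18 | tert-butyl({(1R,4E,8E)-11-(furan-3-yl)-4,8-dimethyl-1-[(2S)-2-methyloxiran-2-yl]undeca-4,8-dien-1-yl}oxy)dimethylsilane | C[C@]1(CO1)[C@H](O[Si](C)(C)C(C)(C)C)CC/C(C)=C/CC/C(C)=C/CCc2ccoc2
F7 | step 18 | methyl (5S)-5-[(1R,4E,8E)-1-{[tert-butyl(dimethyl)silyl]oxy}-11-(furan-3-yl)-4,8-dimethylundeca-4,8-dien-1-yl]-5-methyl-2-oxooxolane-3-carboxylate (C3 epimers) | COC(=O)C1C[C@](C)(OC1=O)[C@H](O[Si](C)(C)C(C)(C)C)CC/C(C)=C/CC/C(C)=C/CCc2ccoc2
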